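**Strategy.** The route cuts C3–O and C3–C4 of the 3-hydroxyisoflavanone. C3 is fully substituted and bonded to the hydroxyl oxygen, ring B (C1'), C2 and C4, so a ring B aryl carbene carbon can become C3, with its ester carbon as C2. In one operation the carbene from a 2,4-bis(silyloxy)phenyl diazoacetate takes up 4-methoxybenzyl alcohol as an oxonium ylide, which adds enantioselectively to a ring A 2-fluorobenzaldehyde (CHO becomes C4, C–F becomes C8a). No ring forms there; ring C is closed later by fluoride displacement at C8a. The precursors are a bis(triisopropylsilyl)-protected aryldiazoacetate, the alcohol and a MOM-protected 3,5-diprenyl-2-fluorobenzaldehyde.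

Key step: step 6

Assumption: the sense of induction of the zirconium BINOLate cannot be predicted with certainty for these substrates. Step 6 is written for the BINOL enantiomer that gives the (2S) coupling product; a test run settles the choice.

Remarks on the chemistry:
- The target is (3R). The coupling product is (2S) with the same spatial arrangement; the descriptor changes only because the CIP ranking of the C3 substituents changes along the route. No structural correction is needed.
- Ring B carries triisopropylsilyl groups, not smaller silyl groups. O2' later sits close to alkoxides (reduction, ring closure) and to liberated fluoride, where a smaller aryl silyl ether could migrate or be cleaved.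
- The ring A aldehyde is made by cross-coupling of a dibromide, which is shorter than repeated ether rearrangements.

**Step 1**
Reactants: 1 methyl 2,4-dihydroxyphenylacetate
Product: 2 methyl 2-[2,4-bis(triisopropylsilyloxy)phenyl]acetate
Conditions: TIPSCl (2.5 equiv), imidazole (5 equiv), DMF, rt to 40 °C
Reagents that add atoms: triisopropylsilyl chloride, CC(C)[Si](Cl)(C(C)C)C(C)C
Why: Imidazole-mediated O-silylation of both phenols should be faster than lactonisation of the 2-hydroxyphenylacetate, and a silyl ether at O2' offers the later carbene no C–H bond alpha to oxygen for 1,5-insertion.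

**Step 2**
Reactants: 2 methyl 2-[2,4-bis(triisopropylsilyloxy)phenyl]acetate
Product: 3 methyl 2-diazo-2-[2,4-bis(triisopropylsilyloxy)phenyl]acetate
Conditions: p-ABSA (1.3 equiv), DBU (1.5 equiv), MeCN, 0 °C to rt
Reagents that add atoms: 4-acetamidobenzenesulfonyl azide, CC(=O)Nc1ccc(cc1)S(=O)(=O)N=[N+]=[N-]
Why: Regitz diazo transfer, in which the DBU-generated arylacetate enolate attacks the terminal nitrogen of the sulfonyl azide and the triazene collapses to the diazo ester, is standard for methyl arylacetates, and the aryl TIPS ethers should tolerate DBU in dry acetonitrile.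

**Step 3**
Reactants: 4 2-fluoro-4-hydroxybenzaldehyde
Product: 5 3,5-dibromo-2-fluoro-4-hydroxybenzaldehyde
Conditions: Br2 (2.1 equiv), NaOAc, AcOH, rt
Reagents that add atoms: bromine, BrBr
Why: Electrophilic aromatic bromination is directed by the phenol to its two ortho positions (C3 and C5), the para position being blocked by the formyl group, and buffered acetic acid avoids bromodeformylation.

**Step 4**
Reactants: 5 3,5-dibromo-2-fluoro-4-hydroxybenzaldehyde
Product: 6 3,5-dibromo-2-fluoro-4-(methoxymethoxy)benzaldehyde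
Conditions: MOMCl, iPr2NEt, CH2Cl2, 0 °C to rt
Reagents that add atoms: chloromethyl methyl ether, COCCl
Why: O-alkylation of the acidic, hindered phenol with the small and very reactive chloromethyl ether gives an acetal that is stable to the cross-coupling, the base and the hydride steps ahead.

**Step 5**
Reactants: 6 3,5-dibromo-2-fluoro-4-(methoxymethoxy)benzaldehyde
Product: 7 2-fluoro-4-(methoxymethoxy)-3,5-bis(3-methylbut-2-enyl)benzaldehyde
Conditions: Bu3SnCH2CH=CMe2 (2.6 equiv), Pd(PPh3)4 (10 mol%), DMF, 100 °C
Reagents that add atoms: tributyl(3-methylbut-2-enyl)stannane, CC(C)=CC[Sn](CCCC)(CCCC)CCCC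
Why: Twofold Stille coupling should work because both C–Br bonds are activated for oxidative addition by the formyl group, and the allylpalladium intermediate reductively eliminates at its unhindered primary terminus to give the linear prenyl groups.

**Step 6**
Reactants: 3 methyl 2-diazo-2-[2,4-bis(triisopropylsilyloxy)phenyl]acetate; 7 2-fluoro-4-(methoxymethoxy)-3,5-bis(3-methylbut-2-enyl)benzaldehyde; 8 4-methoxybenzyl alcohol
Product: 10 methyl (2S)-2-[2,4-bis(triisopropylsilyloxy)phenyl]-3-[2-fluoro-4-(methoxymethoxy)-3,5-bis(3-methylbut-2-enyl)phenyl]-3-hydroxy-2-[(4-methoxyphenyl)methoxy]propanoate (carbinol carbon as formed), via oxonium ylide 9 (not isolated)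
Conditions: Rh2(OAc)4 (2 mol%), Zr(OBu)4 (15 mol%), BINOL (30 mol%, the enantiomer chosen to give (2S)-10), 4 Å MS, CH2Cl2, 0 °C to rt, slow addition of 3 (1.3 equiv) to 7 and 8 (1.2 equiv)
Reagents that add atoms: none
Why: Rh2(OAc)4 converts 3 into a rhodium carbene whose carbon (future C3) is attacked by the hydroxyl oxygen of 8 to give oxonium ylide 9 (equivalently a rhodium-associated enol), and before a 1,2-proton shift completes O–H insertion this species adds through carbon to aldehyde 7 bound to the chiral zirconium BINOLate, forming C3–O and C3–C4 in one operation. The closest known reaction type is the three-component aldol-type trapping of alcohol-derived oxonium ylides of aryldiazoacetates by aromatic aldehydes under Rh2(OAc)4 with a chiral Lewis or Brønsted acid co-catalyst. No ring is closed. The new fully substituted stereocenter C3 is controlled by the catalyst, which holds the aldehyde and the enol oxygen in a closed array and exposes one enantiotopic face of the enol; the carbinol configuration at C4 is left as formed because step 8 removes it. The step needs trapping to outrun proton transfer, which the inductively activated ortho-fluoro aldehyde, the Lewis acid and the slow addition of 3 should secure. It also needs the carbene to prefer O–H over the prenyl alkenes and over C–H bonds near O2', which the hindered trisubstituted alkenes and the silyl ethers (no C–H alpha to oxygen) should secure.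

**Step 7**
Reactants: 10 methyl (2S)-2-[2,4-bis(triisopropylsilyloxy)phenyl]-3-[2-fluoro-4-(methoxymethoxy)-3,5-bis(3-methylbut-2-enyl)phenyl]-3-hydroxy-2-[(4-methoxyphenyl)methoxy]propanoate
Product: 11 (2R)-2-[2,4-bis(triisopropylsilyloxy)phenyl]-1-[2-fluoro-4-(methoxymethoxy)-3,5-bis(3-methylbut-2-enyl)phenyl]-2-[(4-methoxyphenyl)methoxy]propane-1,3-diol (C1 as formed)
Conditions: LiBH4 (3 equiv), MeOH (3 equiv), THF, 0 °C to rt
Reagents that add atoms: none
Why: LiBH4 ester reduction is assisted by the neighbouring hydroxyl (an alkoxyborohydride delivers hydride internally), the boron-bound aldolate should be too weakly basic for retro-aldol cleavage at this temperature, and C3 has no alpha-hydrogen to epimerise.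

**Step 8**
Reactants: 11 (2R)-2-[2,4-bis(triisopropylsilyloxy)phenyl]-1-[2-fluoro-4-(methoxymethoxy)-3,5-bis(3-methylbut-2-enyl)phenyl]-2-[(4-methoxyphenyl)methoxy]propane-1,3-diol
Product: 12 (2R)-2-[2,4-bis(triisopropylsilyloxy)phenyl]-1-[2-fluoro-4-(methoxymethoxy)-3,5-bis(3-methylbut-2-enyl)phenyl]-3-hydroxy-2-[(4-methoxyphenyl)methoxy]propan-1-one
Conditions: MnO2 (activated, 20 equiv), CH2Cl2, rt
Reagents that add atoms: none
Why: MnO2 oxidation is selective for the benzylic, para-alkoxy-activated carbinol over the saturated neopentyl-type primary alcohol, so the ketone that will activate the C–F bond is made without a protecting group and both C4 epimers converge.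

**Step 9**
Reactants: 12 (2R)-2-[2,4-bis(triisopropylsilyloxy)phenyl]-1-[2-fluoro-4-(methoxymethoxy)-3,5-bis(3-methylbut-2-enyl)phenyl]-3-hydroxy-2-[(4-methoxyphenyl)methoxy]propan-1-one
Product: 13 (3R)-3-[2,4-bis(triisopropylsilyloxy)phenyl]-7-(methoxymethoxy)-3-[(4-methoxyphenyl)methoxy]-6,8-bis(3-methylbut-2-enyl)chroman-4-one
Conditions: NaH (1.2 equiv), THF, 0 °C to rt
Reagents that add atoms: none
Why: Intramolecular nucleophilic aromatic substitution, in which the primary alkoxide attacks C8a (activated by the ortho ketone) in a six-membered addition–elimination, should be fast, and in THF the fluoride leaves as insoluble NaF that cannot attack the aryl silyl ethers.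

**Step 10**
Reactants: 13 (3R)-3-[2,4-bis(triisopropylsilyloxy)phenyl]-7-(methoxymethoxy)-3-[(4-methoxyphenyl)methoxy]-6,8-bis(3-methylbut-2-enyl)chroman-4-one
Product: 14 (3R)-3-[2,4-bis(triisopropylsilyloxy)phenyl]-3-hydroxy-7-(methoxymethoxy)-6,8-bis(3-methylbut-2-enyl)chroman-4-one
Conditions: DDQ (1.5 equiv), CH2Cl2/pH 7 buffer (10:1), 0 °C
Reagents that add atoms: none
Why: Oxidative 4-methoxybenzyl ether cleavage by DDQ (benzylic hydride abstraction, then hydrolysis of the oxocarbenium ion) is run while every phenol is still capped, so the prenyl groups cannot enter DDQ-mediated chromene formation, and the buffer protects the acetal and silyl ethers.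

**Step 11**
Reactants: 14 (3R)-3-[2,4-bis(triisopropylsilyloxy)phenyl]-3-hydroxy-7-(methoxymethoxy)-6,8-bis(3-methylbut-2-enyl)chroman-4-one
Product: 15 (3R)-3-[2,4-bis(triisopropylsilyloxy)phenyl]-3,7-dihydroxy-6,8-bis(3-methylbut-2-enyl)chroman-4-one
Conditions: HCl (0.5 M), MeOH/THF (3:1), 0 °C to rt, NaHCO3 quench
Reagents that add atoms: none
Why: Acid-catalysed transacetalisation to methanol removes the MOM group of the 4-acylphenol, the most acid-labile group present, while aryl TIPS ethers, the tertiary carbinol (alpha to a carbonyl and so reluctant to ionise) and the prenyl groups should tolerate dilute acid at or below room temperature.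

**Step 12**
Reactants: 15 (3R)-3-[2,4-bis(triisopropylsilyloxy)phenyl]-3,7-dihydroxy-6,8-bis(3-methylbut-2-enyl)chroman-4-one
Product: 16 (3R)-3-(2,4-dihydroxyphenyl)-3,7-dihydroxy-6,8-bis(3-methylbut-2-enyl)chroman-4-one (CNP0211715.1)
Conditions: Bu4NF (2.5 equiv), AcOH (2.5 equiv), THF, 0 °C
Reagents that add atoms: none
Why: Fluoride-induced desilylation of both aryl silyl ethers is buffered with acetic acid so that no free phenoxide or tertiary alkoxide can trigger alpha-ketol rearrangement or ring opening, and the C3 stereocenter is not touched.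

**Compound list**
1 | methyl 2,4-dihydroxyphenylacetate | COC(=O)Cc1ccc(O)cc1O | starting material
2 | methyl 2-[2,4-bis(triisopropylsilyloxy)phenyl]acetate | COC(=O)Cc1ccc(O[Si](C(C)C)(C(C)C)C(C)C)cc1O[Si](C(C)C)(C(C)C)C(C)C | intermediate
3 | methyl 2-diazo-2-[2,4-bis(triisopropylsilyloxy)phenyl]acetate | COC(=O)C(=[N+]=[N-])c1ccc(O[Si](C(C)C)(C(C)C)C(C)C)cc1O[Si](C(C)C)(C(C)C)C(C)C | intermediate
4 | 2-fluoro-4-hydroxybenzaldehyde | O=Cc1ccc(O)cc1F | starting material
5 | 3,5-dibromo-2-fluoro-4-hydroxybenzaldehyde | O=Cc1cc(Br)c(O)c(Br)c1F | intermediate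
6 | 3,5-dibromo-2-fluoro-4-(methoxymethoxy)benzaldehyde | COCOc1c(Br)cc(C=O)c(F)c1Br | intermediate
7 | 2-fluoro-4-(methoxymethoxy)-3,5-bis(3-methylbut-2-enyl)benzaldehyde | CC(C)=CCc1cc(C=O)c(F)c(CC=C(C)C)c1OCOC | intermediate
8 | 4-methoxybenzyl alcohol | COc1ccc(CO)cc1 | starting material
9 | oxonium ylide from 3 and 8 (not isolated) | COC(=O)[C-](c1ccc(O[Si](C(C)C)(C(C)C)C(C)C)cc1O[Si](C(C)C)(C(C)C)C(C)C)[OH+]Cc1ccc(OC)cc1 | intermediate
10 | methyl (2S)-2-[2,4-bis(triisopropylsilyloxy)phenyl]-3-[2-fluoro-4-(methoxymethoxy)-3,5-bis(3-methylbut-2-enyl)phenyl]-3-hydroxy-2-[(4-methoxyphenyl)methoxy]propanoate | COC(=O)[C@](OCc1ccc(OC)cc1)(c1ccc(O[Si](C(C)C)(C(C)C)C(C)C)cc1O[Si](C(C)C)(C(C)C)C(C)C)C(O)c1cc(CC=C(C)C)c(OCOC)c(CC=C(C)C)c1F | intermediate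
11 | (2R)-2-[2,4-bis(triisopropylsilyloxy)phenyl]-1-[2-fluoro-4-(methoxymethoxy)-3,5-bis(3-methylbut-2-enyl)phenyl]-2-[(4-methoxyphenyl)methoxy]propane-1,3-diol | OC[C@](OCc1ccc(OC)cc1)(c1ccc(O[Si](C(C)C)(C(C)C)C(C)C)cc1O[Si](C(C)C)(C(C)C)C(C)C)C(O)c1cc(CC=C(C)C)c(OCOC)c(CC=C(C)C)c1F | intermediate
12 | (2R)-2-[2,4-bis(triisopropylsilyloxy)phenyl]-1-[2-fluoro-4-(methoxymethoxy)-3,5-bis(3-methylbut-2-enyl)phenyl]-3-hydroxy-2-[(4-methoxyphenyl)methoxy]propan-1-one | OC[C@](OCc1ccc(OC)cc1)(c1ccc(O[Si](C(C)C)(C(C)C)C(C)C)cc1O[Si](C(C)C)(C(C)C)C(C)C)C(=O)c1cc(CC=C(C)C)c(OCOC)c(CC=C(C)C)c1F | intermediate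
13 | (3R)-3-[2,4-bis(triisopropylsilyloxy)phenyl]-7-(methoxymethoxy)-3-[(4-methoxyphenyl)methoxy]-6,8-bis(3-methylbut-2-enyl)chroman-4-one | CC(C)=CCc1cc2c(c(CC=C(C)C)c1OCOC)OC[C@](OCc1ccc(OC)cc1)(c1ccc(O[Si](C(C)C)(C(C)C)C(C)C)cc1O[Si](C(C)C)(C(C)C)C(C)C)C2=O | intermediate
14 | (3R)-3-[2,4-bis(triisopropylsilyloxy)phenyl]-3-hydroxy-7-(methoxymethoxy)-6,8-bis(3-methylbut-2-enyl)chroman-4-one | CC(C)=CCc1cc2c(c(CC=C(C)C)c1OCOC)OC[C@](O)(c1ccc(O[Si](C(C)C)(C(C)C)C(C)C)cc1O[Si](C(C)C)(C(C)C)C(C)C)C2=O | intermediate
15 | (3R)-3-[2,4-bis(triisopropylsilyloxy)phenyl]-3,7-dihydroxy-6,8-bis(3-methylbut-2-enyl)chroman-4-one | CC(C)=CCc1cc2c(c(CC=C(C)C)c1O)OC[C@](O)(c1ccc(O[Si](C(C)C)(C(C)C)C(C)C)cc1O[Si](C(C)C)(C(C)C)C(C)C)C2=O | intermediate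
16 | (3R)-3-(2,4-dihydroxyphenyl)-3,7-dihydroxy-6,8-bis(3-methylbut-2-enyl)chroman-4-one | CC(C)=CCc1cc2c(c(CC=C(C)C)c1O)OC[C@](O)(c1ccc(O)cc1O)C2=O | target

**Step count.** Total: 12 steps. Longest linear sequence: 10 steps (4 to 16, steps 3 to 12); the diazo ester arm (steps 1 and 2) joins at step 6.

**Steps most likely to fail**

1. Step 6. Proton transfer within the ylide may outrun capture by the moderately electrophilic aldehyde, so that only O–H insertion occurs, or the congested ortho-silyloxy enol may add with poor facial selectivity. The fallback splits the bond construction into two classical operations and replaces catalytic induction by resolution. Setting out from 3, Rh2(OAc)4 (1 mol%) and 8 in CH2Cl2 should give racemic methyl 2-[2,4-bis(triisopropylsilyloxy)phenyl]-2-[(4-methoxyphenyl)methoxy]acetate F1 by plain O–H insertion. Its lithium enolate (LiN(iPr)2, THF, −78 °C) is added to aldehyde 7 and quenched cold to give the racemic aldol methyl 2-[2,4-bis(triisopropylsilyloxy)phenyl]-3-[2-fluoro-4-(methoxymethoxy)-3,5-bis(3-methylbut-2-enyl)phenyl]-3-hydroxy-2-[(4-methoxyphenyl)methoxy]propanoate F2. The diastereomers of F2 are separated on silica gel and each is resolved by preparative chromatography on a chiral stationary phase; the (2S) fractions rejoin the route as 10.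

2. Step 5. The second coupling, at the bromide flanked by fluorine and the MOM ether, may stall, or allyl transposition may deliver 1,1-dimethylallyl isomers. The fallback removes the regiochemical question by coupling an unsubstituted allyl group and building the prenyl terminus afterwards. Setting out from 6, Stille coupling with allyltributylstannane (Pd(PPh3)4, toluene, 100 °C) should give 2-fluoro-4-(methoxymethoxy)-3,5-di(prop-2-enyl)benzaldehyde F3. Twofold cross-metathesis with excess 2-methylbut-2-ene (second-generation Grubbs catalyst RuCl2(=CHPh)(H2IMes)(PCy3), CH2Cl2, 40 °C) then converts both allyl groups into prenyl groups and returns to 7.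

3. Step 11. Under protic acid the freed 7-hydroxyl (or methanol) may add to a neighbouring prenyl double bond, or the tertiary benzylic carbinol may ionise. The fallback avoids Brønsted acid by exchanging the acetal for a silyl group and merges the last two steps. Setting out from 14, TMSOTf (4 equiv) and 2,2'-bipyridyl (6 equiv) in MeCN at 0 °C to rt should convert the aryl MOM ether into the aryl trimethylsilyl ether and, with excess reagent, silylate the tertiary hydroxyl, giving (3R)-3-[2,4-bis(triisopropylsilyloxy)phenyl]-6,8-bis(3-methylbut-2-enyl)-3,7-bis(trimethylsilyloxy)chroman-4-one F4. Without purification, Bu4NF/AcOH in THF at 0 °C removes all four silyl groups and arrives directly at 16, bypassing 15.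

**Further compounds**
F1 | step 6 | methyl 2-[2,4-bis(triisopropylsilyloxy)phenyl]-2-[(4-methoxyphenyl)methoxy]acetate (racemic) | COC(=O)C(OCc1ccc(OC)cc1)c1ccc(O[Si](C(C)C)(C(C)C)C(C)C)cc1O[Si](C(C)C)(C(C)C)C(C)C
F2 | step 6 | methyl 2-[2,4-bis(triisopropylsilyloxy)phenyl]-3-[2-fluoro-4-(methoxymethoxy)-3,5-bis(3-methylbut-2-enyl)phenyl]-3-hydroxy-2-[(4-methoxyphenyl)methoxy]propanoate (racemic, both diastereomers) | COC(=O)C(OCc1ccc(OC)cc1)(c1ccc(O[Si](C(C)C)(C(C)C)C(C)C)cc1O[Si](C(C)C)(C(C)C)C(C)C)C(O)c1cc(CC=C(C)C)c(OCOC)c(CC=C(C)C)c1F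
F3 | step 5 | 2-fluoro-4-(methoxymethoxy)-3,5-di(prop-2-enyl)benzaldehyde | C=CCc1cc(C=O)c(F)c(CC=C)c1OCOC
F4 | step 11 | (3R)-3-[2,4-bis(triisopropylsilyloxy)phenyl]-6,8-bis(3-methylbut-2-enyl)-3,7-bis(trimethylsilyloxy)chroman-4-one | CC(C)=CCc1cc2c(c(CC=C(C)C)c1O[Si](C)(C)C)OC[C@](O[Si](C)(C)C)(c1ccc(O[Si](C(C)C)(C(C)C)C(C)C)cc1O[Si](C(C)C)(C(C)C)C(C)C)C2=O
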